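## Structural features

The target 17 is a diaryl ether that joins two arenes of polyketide origin through one oxygen atom. Ring A is a 1H-isochromen-1-one (isocoumarin) with a pentyl group at C3, a methoxy group at C6 and the ether oxygen at C8, peri to the lactone carbonyl C1. Ring B is a benzoic acid with a single ring hydrogen: C1' carries CO2H, C2' a 2-oxoheptyl chain, C3' the ether oxygen, C4' and C6' hydroxyls and C5' hydrogen. There is no stereocentre, so no stereocentres stand next to each other and the problem is one of regiochemistry and of telling like groups apart. The 2-oxoheptyl keto acid of ring B is the open form of a second 3-pentylisocoumarin, so the two halves differ only in that ring A is lactonised and ring B is not; dehydrating acid can close ring B, hydroxide or alkoxide can open ring A, and the β-resorcylic acid of ring B can lose CO2 in hot acid. The real difficulty is the ether oxygen, which sits between two substituted carbons on ring B (C2' and C4') and next to the peri carbonyl on ring A, a poor setting for a late aryl–oxygen coupling. The key step exploits the fact that C1' to C6' of ring B, with oxygen on C4' and C6' and carbon on C1' and C2', are a folded poly-β-carbonyl chain: the ether oxygen can be placed on the sp3 carbon that becomes C3' and the ring closed afterwards by an aldol bond between C1' and C2'.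

## Logic of the disconnections

17 to 16. The cuts are the four C–O bonds of two acetal carbons: the side-chain ketone on C2' is re-masked as its dioxolane, and the C1' carboxyl and the C6' hydroxyl are tied back into the six-membered isopropylidene acylal. The reason is that 16 is the form in which ring B leaves the ring-forming step, and that both masks fall to aqueous acid, which leaves the lactone of ring A closed, so the two carboxyls are never in the same state. The gain is an endgame of one operation. The forward step needs an acid that is wet and mild enough that the freed keto acid of ring B neither lactonises nor decarboxylates.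

16 to 14. The cut is the C1'–C2' bond of ring B, with water added back across C2' and C3' (15 is the hydrated stage). This unfolds the pentasubstituted benzene into a chain in which C1' is C5 of a dioxinone, C2' and C4' are ketones and C3' is an sp3 methine that already carries the ether oxygen. The gain is one ring and five contiguous substituents exchanged for a chain made by carbonyl chemistry, and the hindered ether becomes an ordinary alkyl aryl ether. The forward step must fold in one way only, under a base mild enough for the lactone of ring A and for the dioxolane, and must lose water from 15.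

14 to 10 and 13. The cut is the bond between the aryloxy-bearing carbon (future C3') and the ketone carbon that becomes C2'. In 10 this carbon is the α' position of a ketone whose other α position is more acidic, the situation in which a dianion reacts at the carbon deprotonated last. The acyl partner 13 carries a leaving group that holds the adduct at the tetrahedral stage, so the strongly acidic β-diketone appears only on work-up. The gain is a convergent union of a C24 and a C10 unit. The demand is that a strongly basic dianion spares the lactone of ring A and that 13 is attacked at its carbonyl carbon and not deprotonated next to its ketal.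

13 to 12 to 11. The cuts are the amide C–N bond and then the two C–O bonds of the dioxolane. These are functional-group changes: the side-chain ketone must be hidden before any enolate chemistry, and the ester of 11 is a poor acyl donor toward a dianion. The gain is that the C10 unit comes from one commercial β-keto ester. The forward steps must ketalise the ketone without touching the ester and convert the ester into the amide without β-elimination.

10 to 8 and 9. The cut is the bond between the methylene on C6 of the dioxinone and the ketone carbon that becomes C4'. The reason is that 9 is deprotonated at its methyl group and acylated at that γ-carbon, so four carbons of ring B and its masked carboxyl arrive as one commercial unit. The gain is that 8 is a simple two-carbon derivative of the ring A phenol. The demand is that the lithium dienolate chooses the amide carbonyl of 8 over the lactone carbonyl.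

8 to 6 and 7. The cut is the O–CH2 bond of the ether. This is the bond that is hard to make between two arenes; cut here it is an SN2 displacement at a primary carbon next to a carbonyl group, the most forgiving way to alkylate a chelated phenol. The gain is that ring A is released as a free-standing phenol. The forward step needs a base that deprotonates the phenol without opening the lactone.

6 to 5 to 2 and 4. The cuts are the lactone O2–C1 bond, which opens the enol lactone to a keto ester, and then the C4–C3 bond between the benzylic carbon and the ketone. The reason is that the benzylic methyl group of 2 is acidified by the ortho ester, so the C3 side of ring A can be added as one acyl unit. The gain is that ring A is reduced to a simple toluate. The forward steps need a carbanion that adds only once to the acyl donor and a lactonisation that engages the ketone enol.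

2 to 1 and 4 to 3. The cuts are the O–CH3 bond at C4 of the benzoate and the amide C–N bond. Both lead to commercial materials. The demand is that the methylation distinguishes the two hydroxyls of 1, which the hydrogen bond of the 2-hydroxyl to the ester should provide.

## Other disconnections considered

Alternative 1: The cut is at both aryl–CH2 bonds (C4a–C4 of ring A and C2'–CH2 of ring B) of the bis(2-oxoheptyl) diaryl ether diester A1, leading back to the dibromo diaryl ether A2 and two molecules of 1-chloroheptan-2-one A3. The forward key step is a twofold electroreductive coupling with NiBr2(2,2'-bipyridine) at the cathode and a sacrificial zinc anode. Zerovalent nickel inserts into each C–Br bond and the arylnickel species is joined to the α-carbon of A3; no ring is closed. A1 would then need acidolysis of the tert-butyl ester with enol lactonisation of ring A, and hydrogenolysis of the benzyl groups.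
- In its favour: both C7 ketone chains come from one cheap reagent in one operation, the ring B ketone needs no mask, and the two carboxyls are told apart by tert-butyl against benzyl ester.
- Better than the chosen plan on one point: the last step is a neutral hydrogenolysis, so the free resorcylic acid never meets aqueous acid.
- Against it: the hard ether is moved to the front and not solved. A2 requires an aryl–oxygen bond between two ortho-flanked carbons, the coupling the chosen plan avoids. The ring B bromide lies between an ester and an aryloxy group, where oxidative addition and coupling may be slow and cathodic hydrodebromination may compete. Two couplings in one molecule multiply any shortfall, A3 is enolisable and reducible, and the hydrogenolysis must spare the C3=C4 bond of the lactone.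
- Comparison: this plan decorates two finished arenes, while the chosen plan builds ring B around the oxygen. Its mechanism is organometallic and radical where the chosen one is polar carbonyl chemistry. The step count would be about equal only if A2 were readily available.

Alternative 2: The cuts are the O2–C3 bond of ring A and the carbonyl of the ring B side chain in triallyl β-collatolic acid A4, leading back to the dialkyne A5. A5 carries an o-(hept-1-ynyl)benzoic acid on ring A and an allyl o-(hept-2-ynyl)benzoate on ring B. The forward key step uses Ph3PAuNTf2 in wet dioxane. Monovalent gold activates both alkynes; the ring A acid adds 6-endo-dig to close the pyranone, and the ring B ester carbonyl adds 6-exo-dig to C2 of the hept-2-ynyl chain, after which water opens the cyclic cation to ketone and ester. Removal of three allyl groups with zerovalent palladium would finish the synthesis.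
- In its favour: the conditions are neutral, the position of the ketone is fixed by geometry, and acid and allyl ester are different from the start.
- Equal or better than the chosen plan on two points: no strong base ever meets the lactone, and the final deallylation is cold and neutral, which is safer for the resorcylic acid than an aqueous acid finish.
- Against it: A5 again needs the hindered diaryl ether, and in addition two alkynes at crowded positions. 5-exo-dig closure to an alkylidene phthalide competes with the 6-endo mode. The allyl group may leave from the cyclic cation and give a ring B isocoumarin. The doubly activated CH2 may isomerise to an allene, and allyl aryl ethers are not inert to cationic gold.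
- Comparison: the structural logic (two alkynes as latent lactone and keto acid) is elegant, and the mechanism is π-acid catalysis against enolate chemistry. Ring B must still be fully substituted by arene chemistry before the ether is made, so the route would probably be longer.

Alternative 3: The cut is the C5–C6 bond of ring A in the 6-hydroxyisocoumarin aryl ether A6, leading back to the pyranone A7, a 4-methyl-6-pentyl-2-pyranone with a β-aryloxy acrylate at C3 whose aryl group is the protected ring B. The forward key step is deprotonation of the 4-methyl group with LiN(SiMe3)2 and attack of the carbanion on the acrylate ester carbonyl (6-exo-trig, a vinylogous Claisen condensation). Loss of alkoxide and tautomerisation give the C6 phenol. O-Methylation, hydrogenolysis and ketal hydrolysis would follow.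
- Equal to the chosen plan on the central point: two arenes are never coupled at oxygen, since the ether could be made by conjugate addition of the ring B phenol to an ynoate.
- Better on two smaller points: the C6 oxygen is born free and unique, so its methylation is unambiguous, and the end needs acid only for a dioxolane.
- Against it: ring B, the harder ring, must be made beforehand as a fully substituted and protected phenol, whereas the chosen plan makes ring B in its key step. The α-methylene of the 6-pentyl group is also vinylogously acidic, so the site of deprotonation is not secured by the substrate. The acrylate must have the E geometry that places ester and pyranone cis. The β-aryloxy acrylate can lose aryloxide by addition–elimination.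
- Comparison: both plans build a benzene ring from an open chain by enolate acylation or aldol chemistry, but this one builds the easy ring and buys the hard one. On step economy it should be clearly longer.

Key step: step 10

## Remarks on the chemistry

- Numbering: ring A is numbered as 1H-isochromen-1-one (C1 carbonyl, O2, C3 to C8a); ring B carries primes, C1' being the carboxyl-bearing carbon.
- Compounds 14 and 16 differ by one molecule of water and their constitutions are consistent with the bond formed in step 10. 14 is drawn in the triketo form and is racemic and stereolabile at the aryloxy methine.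
- The ether oxygen is attached by SN2 alkylation (step 5) and not by insertion of a rhodium carbenoid into the O–H bond. A carbenoid next to a ketone whose β-carbon is a dioxolane has a ketal oxygen and a C–H bond of the pentyl chain in a 1,5 relation; five-membered oxonium ylide formation with [1,2]-shift and 1,5 C–H insertion would compete with a chelated phenol.
- A 2-aryloxy-3-oxo ester cannot serve as the electrophile toward a lithium dienolate, because its methine is deprotonated first. The dioxinone is therefore attached first (step 6) and the side-chain unit second (step 9), each through an N-methoxy-N-methylamide.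
- Assumption: hexanoyl chloride 3 and 2-chloro-N-methoxy-N-methylacetamide 7 are taken as commercial.

## Route

Step 1
Reactants: 1 methyl 2,4-dihydroxy-6-methylbenzoate
Product: 2 methyl 2-hydroxy-4-methoxy-6-methylbenzoate
Conditions: MeI (1.05 equiv), K2CO3, acetone, rt to 40 °C
Reagents that add atoms: iodomethane, CI
Why: Williamson ether synthesis; the 2-hydroxyl is held in a hydrogen bond to the ester carbonyl and is less acidic and less nucleophilic than the para 4-hydroxyl, so one equivalent of MeI should methylate O4 only.

Step 2
Reactants: 3 hexanoyl chloride
Product: 4 N-methoxy-N-methylhexanamide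
Conditions: MeNH(OMe)·HCl, K2CO3, CH2Cl2–H2O, 0 °C to rt
Reagents that add atoms: N,O-dimethylhydroxylamine hydrochloride, CNOC.Cl
Why: Schotten–Baumann acylation of the hydroxylamine nitrogen by the acid chloride gives the Weinreb amide needed for a clean ketone synthesis in step 3.

Step 3
Reactants: 2 methyl 2-hydroxy-4-methoxy-6-methylbenzoate, 4 N-methoxy-N-methylhexanamide
Product: 5 methyl 2-hydroxy-4-methoxy-6-(2-oxoheptyl)benzoate
Conditions: LiN(i-Pr)2 (2.2 equiv), THF, −78 °C; then 4, −78 to −40 °C; aq. HCl
Reagents that add atoms: none
Why: Two equivalents of amide base give the phenoxide and then the laterally lithiated o-toluate, whose benzylic carbanion adds to the amide; the chelated tetrahedral adduct survives until the acid quench, so neither a second addition nor enolisation of the new ketone consumes the dianion (Weinreb ketone synthesis).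

Step 4
Reactants: 5 methyl 2-hydroxy-4-methoxy-6-(2-oxoheptyl)benzoate
Product: 6 8-hydroxy-6-methoxy-3-pentyl-1H-isochromen-1-one
Conditions: p-TsOH·H2O (cat.), toluene, reflux, Dean–Stark trap
Reagents that add atoms: none
Why: Acid-catalysed enol lactonisation; the enol oxygen of the benzylic ketone attacks the neighbouring ester carbonyl through a six-membered transition state, and removal of methanol drives closure to the conjugated isocoumarin with the chelated 8-hydroxyl left free.

Step 5
Reactants: 6 8-hydroxy-6-methoxy-3-pentyl-1H-isochromen-1-one, 7 2-chloro-N-methoxy-N-methylacetamide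
Product: 8 N-methoxy-2-[(6-methoxy-1-oxo-3-pentyl-1H-isochromen-8-yl)oxy]-N-methylacetamide
Conditions: K2CO3, KI (cat.), DMF, 60 °C
Reagents that add atoms: none
Why: Williamson ether synthesis at a primary α-halo amide carbon (SN2 with in situ chloride–iodide exchange); the peri-chelated phenoxide is a weak nucleophile but this electrophile is highly reactive, and dry carbonate should not open the lactone.

Step 6
Reactants: 8 N-methoxy-2-[(6-methoxy-1-oxo-3-pentyl-1H-isochromen-8-yl)oxy]-N-methylacetamide, 9 2,2,6-trimethyl-4H-1,3-dioxin-4-one
Product: 10 6-{3-[(6-methoxy-1-oxo-3-pentyl-1H-isochromen-8-yl)oxy]-2-oxopropyl}-2,2-dimethyl-4H-1,3-dioxin-4-one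
Conditions: 9, LiN(SiMe3)2, THF, −78 °C; then 8, −78 to −40 °C; AcOH
Reagents that add atoms: none
Why: Crossed Claisen-type acylation; the base removes a proton from the 6-methyl group of 9 and the dienolate reacts at its γ-carbon with the Weinreb amide, whose chelated adduct releases the ketone only on quench, and the amide carbonyl activated by the α-aryloxy group should be attacked in preference to the hindered, donor-substituted lactone carbonyl of ring A.

Step 7
Reactants: 11 methyl 3-oxooctanoate
Product: 12 methyl 2-(2-pentyl-1,3-dioxolan-2-yl)acetate
Conditions: HOCH2CH2OH, p-TsOH·H2O (cat.), toluene, reflux, Dean–Stark trap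
Reagents that add atoms: ethylene glycol, OCCO
Why: Acid-catalysed ketalisation with azeotropic removal of water; the ester is inert and the dioxolane hides the carbonyl that becomes the side-chain ketone of ring B.

Step 8
Reactants: 12 methyl 2-(2-pentyl-1,3-dioxolan-2-yl)acetate
Product: 13 N-methoxy-N-methyl-2-(2-pentyl-1,3-dioxolan-2-yl)acetamide
Conditions: MeNH(OMe)·HCl, i-PrMgCl, THF, −20 to 0 °C; aq. NH4Cl
Reagents that add atoms: N,O-dimethylhydroxylamine hydrochloride, CNOC.Cl
Why: Direct aminolysis of the ester by the chloromagnesium amide formed from the hydroxylamine salt and i-PrMgCl; addition to the ester carbonyl at −20 °C is faster than α-deprotonation, so the β-ketal should not be eliminated.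

Step 9
Reactants: 10 6-{3-[(6-methoxy-1-oxo-3-pentyl-1H-isochromen-8-yl)oxy]-2-oxopropyl}-2,2-dimethyl-4H-1,3-dioxin-4-one, 13 N-methoxy-N-methyl-2-(2-pentyl-1,3-dioxolan-2-yl)acetamide
Product: 14 6-{3-[(6-methoxy-1-oxo-3-pentyl-1H-isochromen-8-yl)oxy]-2,4-dioxo-5-(2-pentyl-1,3-dioxolan-2-yl)pentyl}-2,2-dimethyl-4H-1,3-dioxin-4-one (racemic)
Conditions: LiN(i-Pr)2 (2.2 equiv), THF, −78 °C; then 13, −78 to −30 °C; AcOH, −78 °C
Reagents that add atoms: none
Why: Claisen acylation of a keto-dioxinone dianion; the first equivalent of base enolises the methylene next to the dioxinone, the second removes a proton from the aryloxy-bearing α' carbon, and this last-formed carbanion adds to the Weinreb amide, whose adduct releases the acidic β-diketone only on quench. The ring A lactone should be spared because the tethered carbanion can approach its carbonyl carbon only within the plane of the carbonyl group.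

Step 10
Reactants: 14 6-{3-[(6-methoxy-1-oxo-3-pentyl-1H-isochromen-8-yl)oxy]-2,4-dioxo-5-(2-pentyl-1,3-dioxolan-2-yl)pentyl}-2,2-dimethyl-4H-1,3-dioxin-4-one
Product: 16 7-hydroxy-6-[(6-methoxy-1-oxo-3-pentyl-1H-isochromen-8-yl)oxy]-2,2-dimethyl-5-[(2-pentyl-1,3-dioxolan-2-yl)methyl]-4H-benzo[d][1,3]dioxin-4-one, via cyclic aldol adduct 15 (not isolated)
Conditions: Et3N, CH2Cl2, 0 °C to rt
Reagents that add atoms: none
Why: This is the base-mediated aldol aromatisation of a diketo-dioxinone to an isopropylidene-protected resorcylate, the closest known reaction type being the same cyclisation of chains that lack the aryloxy group. Et3N equilibrates the enolates of 14; the productive one is the dienolate formed at the methylene between the dioxinone and the first ketone, whose charge emerges at C5 of the dioxinone (the future C1'). This carbon adds to the ketone next to the dioxolane-bearing methylene (the future C2') in a 6-(enolendo)-exo-trig closure to give 15, and loss of water across C1'–C2' followed by enolisation of the C4' ketone aromatises ring B. No stereocentre is formed in the product: the two centres of 15 (C2' and C3') are destroyed on aromatisation, so its diastereomers converge. The selectivity needed is regioselective folding, and it is secured because the dioxolane takes the fourth carbonyl out of play, leaving the dioxinone carbon and this one ketone as the only pair that can close a six-membered ring to an aromatisable product. The most acidic site, the aryloxy methine, can reach only the dioxinone carbonyl, which would create a quaternary centre that cannot aromatise, and its stabilised enolate is a poor nucleophile toward an ester-type carbonyl. The ring A lactone and the acetonide are inert to Et3N, and a dioxolane opened reversibly by β-elimination would re-close or be hydrolysed to the same ketone in step 11.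

Step 11
Reactants: 16 7-hydroxy-6-[(6-methoxy-1-oxo-3-pentyl-1H-isochromen-8-yl)oxy]-2,2-dimethyl-5-[(2-pentyl-1,3-dioxolan-2-yl)methyl]-4H-benzo[d][1,3]dioxin-4-one
Product: 17 4,6-dihydroxy-3-[(6-methoxy-1-oxo-3-pentyl-1H-isochromen-8-yl)oxy]-2-(2-oxoheptyl)benzoic acid (β-collatolic acid)
Conditions: CF3CO2H–H2O (3:1), 1,4-dioxane, 40 °C
Reagents that add atoms: water, O
Why: Acid hydrolysis of a ketal and of an acylal; the dioxolane is cleaved first, then ionisation at the isopropylidene carbon and capture by water release acetone, the C6' hydroxyl and the carboxylic acid. The enol lactone of ring A, the methyl ether and the diaryl ether are stable to aqueous acid, and the high water content and moderate temperature are meant to hold back lactonisation of the ring B keto acid and protodecarboxylation.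

## Compound list

1 | methyl 2,4-dihydroxy-6-methylbenzoate | COC(=O)c1c(C)cc(O)cc1O | starting material
2 | methyl 2-hydroxy-4-methoxy-6-methylbenzoate | COC(=O)c1c(C)cc(OC)cc1O | intermediate
3 | hexanoyl chloride | CCCCCC(=O)Cl | starting material
4 | N-methoxy-N-methylhexanamide | CCCCCC(=O)N(C)OC | intermediate
5 | methyl 2-hydroxy-4-methoxy-6-(2-oxoheptyl)benzoate | COC(=O)c1c(CC(=O)CCCCC)cc(OC)cc1O | intermediate
6 | 8-hydroxy-6-methoxy-3-pentyl-1H-isochromen-1-one | CCCCCc1cc2cc(OC)cc(O)c2c(=O)o1 | intermediate
7 | 2-chloro-N-methoxy-N-methylacetamide | ClCC(=O)N(C)OC | starting material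
8 | N-methoxy-2-[(6-methoxy-1-oxo-3-pentyl-1H-isochromen-8-yl)oxy]-N-methylacetamide | CCCCCc1cc2cc(OC)cc(OCC(=O)N(C)OC)c2c(=O)o1 | intermediate
9 | 2,2,6-trimethyl-4H-1,3-dioxin-4-one | CC1=CC(=O)OC(C)(C)O1 | starting material
10 | 6-{3-[(6-methoxy-1-oxo-3-pentyl-1H-isochromen-8-yl)oxy]-2-oxopropyl}-2,2-dimethyl-4H-1,3-dioxin-4-one | CCCCCc1cc2cc(OC)cc(OCC(=O)CC3=CC(=O)OC(C)(C)O3)c2c(=O)o1 | intermediate
11 | methyl 3-oxooctanoate | CCCCCC(=O)CC(=O)OC | starting material
12 | methyl 2-(2-pentyl-1,3-dioxolan-2-yl)acetate | CCCCCC1(CC(=O)OC)OCCO1 | intermediate
13 | N-methoxy-N-methyl-2-(2-pentyl-1,3-dioxolan-2-yl)acetamide | CCCCCC1(CC(=O)N(C)OC)OCCO1 | intermediate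
14 | 6-{3-[(6-methoxy-1-oxo-3-pentyl-1H-isochromen-8-yl)oxy]-2,4-dioxo-5-(2-pentyl-1,3-dioxolan-2-yl)pentyl}-2,2-dimethyl-4H-1,3-dioxin-4-one (racemic, stereolabile methine) | CCCCCc1cc2cc(OC)cc(OC(C(=O)CC3=CC(=O)OC(C)(C)O3)C(=O)CC4(CCCCC)OCCO4)c2c(=O)o1 | intermediate
15 | 5-hydroxy-6-[(6-methoxy-1-oxo-3-pentyl-1H-isochromen-8-yl)oxy]-2,2-dimethyl-5-[(2-pentyl-1,3-dioxolan-2-yl)methyl]-5,6-dihydro-4H-benzo[d][1,3]dioxine-4,7(8H)-dione (cyclic aldol adduct, formed in the flask, mixture of racemic diastereomers) | CCCCCc1cc2cc(OC)cc(OC3C(=O)CC4=C(C(=O)OC(C)(C)O4)C3(O)CC5(CCCCC)OCCO5)c2c(=O)o1 | intermediate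
16 | 7-hydroxy-6-[(6-methoxy-1-oxo-3-pentyl-1H-isochromen-8-yl)oxy]-2,2-dimethyl-5-[(2-pentyl-1,3-dioxolan-2-yl)methyl]-4H-benzo[d][1,3]dioxin-4-one | CCCCCc1cc2cc(OC)cc(Oc3c(O)cc4OC(C)(C)OC(=O)c4c3CC5(CCCCC)OCCO5)c2c(=O)o1 | intermediate
17 | 4,6-dihydroxy-3-[(6-methoxy-1-oxo-3-pentyl-1H-isochromen-8-yl)oxy]-2-(2-oxoheptyl)benzoic acid (β-collatolic acid) | CCCCCC(=O)Cc1c(Oc2cc(OC)cc3cc(CCCCC)oc(=O)c23)c(O)cc(O)c1C(=O)O | target

## Step count and least certain steps

Total step count: 11. Longest linear sequence: 8 steps (steps 1, 3, 4, 5, 6, 9, 10 and 11, from 1 to 17).

Step 10 (key step).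
- What may go wrong: the base may rest on the enolate of the aryloxy methine, so that the dienolate needed for closure forms too slowly. Reversible β-elimination that opens the dioxolane would lower the electrophilicity of the ketone to be attacked. The sequence may stall at 15 if dehydration is slow, and retro-Claisen cleavage of the β-diketone may gain ground.
- Why: the aryloxy group raises the acidity of the central carbon and crowds the ketone, a substitution pattern for which this cyclisation has no close model.
- Fallback: it sets out from 14 and comes back at 17. Heating 14 in toluene at 110 °C with allyl alcohol should expel acetone by retro-[4+2] reaction and trap the acyl ketene as allyl 6-[(6-methoxy-1-oxo-3-pentyl-1H-isochromen-8-yl)oxy]-3,5,7-trioxo-8-(2-pentyl-1,3-dioxolan-2-yl)octanoate F1. Its C2 methylene is a stronger carbon acid than the dioxinone carbon and should close onto the same ketone with Et3N to give allyl 4,6-dihydroxy-3-[(6-methoxy-1-oxo-3-pentyl-1H-isochromen-8-yl)oxy]-2-[(2-pentyl-1,3-dioxolan-2-yl)methyl]benzoate F2. Aqueous acetic acid at room temperature should remove the dioxolane to give allyl 4,6-dihydroxy-3-[(6-methoxy-1-oxo-3-pentyl-1H-isochromen-8-yl)oxy]-2-(2-oxoheptyl)benzoate F3, and Pd(PPh3)4 with morpholine should remove the allyl group to give 17 without 15, 16 or step 11.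

Step 9.
- What may go wrong: proton transfer from the α-methylene of 13 to the dianion, followed by β-elimination of a ketal oxygen; slow addition to a carbonyl group next to a quaternary-substituted methylene; intermolecular attack of the dianion on the lactone of ring A.
- Why: the dianion is a strong base and 13 is a hindered, enolisable acyl donor.
- Fallback: it sets out from 13 and 10 and comes back at 14. It replaces the acylation by aldol addition and oxidation. Reduction of 13 with i-Bu2AlH at −78 °C should give 2-(2-pentyl-1,3-dioxolan-2-yl)acetaldehyde F4, a faster and less hindered electrophile. Addition of the same dianion of 10 at −78 °C should give 6-{4-hydroxy-3-[(6-methoxy-1-oxo-3-pentyl-1H-isochromen-8-yl)oxy]-2-oxo-5-(2-pentyl-1,3-dioxolan-2-yl)pentyl}-2,2-dimethyl-4H-1,3-dioxin-4-one F5 as a mixture of diastereomers. Oxidation with Dess–Martin periodinane should then give 14.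

Step 11.
- What may go wrong: protodecarboxylation of the freed β-resorcylic acid; acid-catalysed enol lactonisation of the ring B keto acid to a second isocoumarin; incomplete cleavage of the acylal because the ionised intermediate re-closes faster than water captures it.
- Why: the acetonide needs more forcing acid than the dioxolane, and the product is acid-sensitive.
- Fallback: it sets out from 16 and comes back at 17. It cleaves the acylal photochemically instead of with acid. Irradiation of a dilute solution of 16 at about 300 nm in aqueous acetonitrile should expel acetone and generate an o-quinone ketene, which water captures to give 4,6-dihydroxy-3-[(6-methoxy-1-oxo-3-pentyl-1H-isochromen-8-yl)oxy]-2-[(2-pentyl-1,3-dioxolan-2-yl)methyl]benzoic acid F6. The dioxolane is then removed with aqueous acetic acid at room temperature to give 17. The isocoumarin also absorbs near this wavelength, so dilution and a filter are needed.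

Step 6.
- What may go wrong: addition of the lithium dienolate to the lactone carbonyl of ring A, or deprotonation of the O–CH2 group of 8, in place of addition to the amide.
- Why: 8 offers two acyl electrophiles and an acidic methylene to a basic nucleophile.
- Fallback: it sets out from 9, 7 and 6 and comes back at 10. It inverts the order so that the lactone never meets a lithium enolate. Acylation of the dienolate of 9 with 7 (LiN(SiMe3)2, THF, −78 °C) should give 6-(3-chloro-2-oxopropyl)-2,2-dimethyl-4H-1,3-dioxin-4-one F7. Alkylation of 6 with F7 (K2CO3, NaI, acetone) should then give 10.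

## Further compounds

F1 | step 10 | allyl 6-[(6-methoxy-1-oxo-3-pentyl-1H-isochromen-8-yl)oxy]-3,5,7-trioxo-8-(2-pentyl-1,3-dioxolan-2-yl)octanoate (racemic) | C=CCOC(=O)CC(=O)CC(=O)C(Oc1cc(OC)cc2cc(CCCCC)oc(=O)c12)C(=O)CC3(CCCCC)OCCO3
F2 | step 10 | allyl 4,6-dihydroxy-3-[(6-methoxy-1-oxo-3-pentyl-1H-isochromen-8-yl)oxy]-2-[(2-pentyl-1,3-dioxolan-2-yl)methyl]benzoate | C=CCOC(=O)c1c(O)cc(O)c(Oc2cc(OC)cc3cc(CCCCC)oc(=O)c23)c1CC4(CCCCC)OCCO4
F3 | step 10 | allyl 4,6-dihydroxy-3-[(6-methoxy-1-oxo-3-pentyl-1H-isochromen-8-yl)oxy]-2-(2-oxoheptyl)benzoate | C=CCOC(=O)c1c(O)cc(O)c(Oc2cc(OC)cc3cc(CCCCC)oc(=O)c23)c1CC(=O)CCCCC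
F4 | step 9 | 2-(2-pentyl-1,3-dioxolan-2-yl)acetaldehyde | CCCCCC1(CC=O)OCCO1
F5 | step 9 | 6-{4-hydroxy-3-[(6-methoxy-1-oxo-3-pentyl-1H-isochromen-8-yl)oxy]-2-oxo-5-(2-pentyl-1,3-dioxolan-2-yl)pentyl}-2,2-dimethyl-4H-1,3-dioxin-4-one (mixture of racemic diastereomers) | CCCCCc1cc2cc(OC)cc(OC(C(=O)CC3=CC(=O)OC(C)(C)O3)C(O)CC4(CCCCC)OCCO4)c2c(=O)o1
F6 | step 11 | 4,6-dihydroxy-3-[(6-methoxy-1-oxo-3-pentyl-1H-isochromen-8-yl)oxy]-2-[(2-pentyl-1,3-dioxolan-2-yl)methyl]benzoic acid | OC(=O)c1c(O)cc(O)c(Oc2cc(OC)cc3cc(CCCCC)oc(=O)c23)c1CC4(CCCCC)OCCO4
F7 | step 6 | 6-(3-chloro-2-oxopropyl)-2,2-dimethyl-4H-1,3-dioxin-4-one | ClCC(=O)CC1=CC(=O)OC(C)(C)O1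
A1 | alternative 1 | tert-butyl 2-{3-[(benzyloxy)carbonyl]-4,6-bis(benzyloxy)-2-(2-oxoheptyl)phenoxy}-4-methoxy-6-(2-oxoheptyl)benzoate | COc1cc(CC(=O)CCCCC)c(C(=O)OC(C)(C)C)c(Oc2c(CC(=O)CCCCC)c(C(=O)OCc3ccccc3)c(OCc4ccccc4)cc2OCc5ccccc5)c1
A2 | alternative 1 | tert-butyl 2-bromo-6-{2-bromo-3-[(benzyloxy)carbonyl]-4,6-bis(benzyloxy)phenoxy}-4-methoxybenzoate | COc1cc(Br)c(C(=O)OC(C)(C)C)c(Oc2c(Br)c(C(=O)OCc3ccccc3)c(OCc4ccccc4)cc2OCc5ccccc5)c1
A3 | alternative 1 | 1-chloroheptan-2-one | CCCCCC(=O)CCl
A4 | alternative 2 | allyl 4,6-bis(allyloxy)-3-[(6-methoxy-1-oxo-3-pentyl-1H-isochromen-8-yl)oxy]-2-(2-oxoheptyl)benzoate (triallyl β-collatolic acid) | CCCCCc1cc2cc(OC)cc(Oc3c(OCC=C)cc(OCC=C)c(C(=O)OCC=C)c3CC(=O)CCCCC)c2c(=O)o1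
A5 | alternative 2 | 2-{3-[(allyloxy)carbonyl]-4,6-bis(allyloxy)-2-(hept-2-yn-1-yl)phenoxy}-6-(hept-1-yn-1-yl)-4-methoxybenzoic acid | CCCCCC#Cc1cc(OC)cc(Oc2c(OCC=C)cc(OCC=C)c(C(=O)OCC=C)c2CC#CCCCC)c1C(=O)O
A6 | alternative 3 | benzyl 4,6-bis(benzyloxy)-3-[(6-hydroxy-1-oxo-3-pentyl-1H-isochromen-8-yl)oxy]-2-[(2-pentyl-1,3-dioxolan-2-yl)methyl]benzoate | CCCCCc1cc2cc(O)cc(Oc3c(OCc4ccccc4)cc(OCc5ccccc5)c(C(=O)OCc6ccccc6)c3CC7(CCCCC)OCCO7)c2c(=O)o1
A7 | alternative 3 | benzyl 4,6-bis(benzyloxy)-3-{[(E)-3-methoxy-1-(4-methyl-2-oxo-6-pentyl-2H-pyran-3-yl)-3-oxoprop-1-en-1-yl]oxy}-2-[(2-pentyl-1,3-dioxolan-2-yl)methyl]benzoate | CCCCCc1cc(C)c(c(=O)o1)/C(Oc2c(OCc3ccccc3)cc(OCc4ccccc4)c(C(=O)OCc5ccccc5)c2CC6(CCCCC)OCCO6)=C\C(=O)OC
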